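**Plan** (target numbering: oxolane O1–C2H2–C3–C4–C5; C5 carries aryl ring A, C4 the CH2OH arm, C3 the exocyclic carbinol carbon Cα, which carries aryl ring B)
Cuts, in order: the ring B–Cα bond (to an aryl pinacol boronate and the O–CH2 carbamate of a primary alcohol); the Cα–O and C3–H bonds (to an exocyclic C3=CH2 alkene); ring bond C3–C4 (radical 5-exo-dig closure of an epoxy propargyl ether); then the O1–C2 ether bond and the vinyl–C5 bond (to silylated vanillin).
Forward: vanillin → vinyl carbinol (resolved) → propargyl ether → epoxide → the only ring (oxolane) by titanocene radical cyclisation → hydroboration → carbamate → lithiation–borylation with ring B → desilylation.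
Stereochemistry: C5 from a Sharpless kinetic resolution; C4 trans to ring A from the radical ring closure; C3 cis to the C4 arm from hydroboration anti to that arm; Cα from (+)-sparteine-directed lithiation followed by a stereospecific boron-to-carbon aryl shift.
Enabling feature: Cα bears only OH, H, ring B and ring carbon C3, so without ring B it is the O–CH2 carbon of a primary alcohol. Its carbamate can be lithiated under reagent control and arylated by 1,2-migration, and no epimerisable aldehyde on the cis-substituted C3 is needed.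

Key step: step 11

Remarks: ArT = 3-methoxy-4-{[tri(propan-2-yl)silyl]oxy}phenyl. (+)-Sparteine is taken to remove the pro-R hydrogen of the O–CH2 group, the mirror image of the established pro-S preference of (−)-sparteine. The phenolic aryl pinacol boronate and both sparteine enantiomers are taken as purchasable.

Step 1
Reactants: 1 vanillin (4-hydroxy-3-methoxybenzaldehyde)
Product: 2 3-methoxy-4-{[tri(propan-2-yl)silyl]oxy}benzaldehyde (ArT–CHO)
Conditions: TIPSCl, imidazole, DMF, rt
Reagents that add atoms: chlorotri(propan-2-yl)silane, CC(C)[Si](Cl)(C(C)C)C(C)C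
Why: Imidazole-assisted silyl ether formation masks the acidic phenol for the organometallic steps; no stereocentre is involved.

Step 2
Reactants: 2 ArT–CHO; 3 vinylmagnesium bromide
Product: 4 rac-1-ArT-prop-2-en-1-ol
Conditions: THF, 0 °C; then aq. NH4Cl
Reagents that add atoms: none
Why: Grignard 1,2-addition of the vinyl nucleophile to the aryl aldehyde should give the racemic allylic alcohol, the aryl silyl ether being inert to RMgX at 0 °C.

Step 3
Reactants: 4 rac-1-ArT-prop-2-en-1-ol
Product: 5 (1R)-1-ArT-prop-2-en-1-ol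
Conditions: Ti(OiPr)4 (cat.), D-(−)-diisopropyl tartrate, t-BuOOH (0.6 equiv), 4 Å molecular sieves, CH2Cl2, −20 °C; unreacted alcohol isolated
Reagents that add atoms: none
Why: Sharpless kinetic resolution: with the D-(−)-tartrate the titanium–tartrate–peroxide complex should epoxidise the (S)-alcohol fast and leave the (R)-alcohol, which fixes the future C5 stereocentre.

Step 4
Reactants: 5 (1R)-1-ArT-prop-2-en-1-ol; 6 3-bromoprop-1-yne (propargyl bromide)
Product: 7 (1R)-1-ArT-prop-2-en-1-yl prop-2-yn-1-yl ether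
Conditions: NaH, Bu4NI (cat.), THF, 0 °C → rt
Reagents that add atoms: none
Why: Williamson etherification of the sodium alkoxide with the propargylic bromide forms the O1–C2 bond without touching the carbinol stereocentre.

Step 5
Reactants: 7 (1R)-1-ArT-prop-2-en-1-yl prop-2-yn-1-yl ether
Product: 8 (S)-ArT(oxiran-2-yl)methyl prop-2-yn-1-yl ether as a mixture of the two oxirane epimers (benzylic geometry as in 7; only its CIP label changes)
Conditions: mCPBA, NaHCO3, CH2Cl2, 0 °C → rt
Reagents that add atoms: 3-chloroperoxybenzoic acid, OOC(=O)c1cccc(Cl)c1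
Why: Prilezhaev epoxidation should occur at the only alkene (alkyne and arene are far less reactive toward the peracid); the new oxirane centre forms without control, which is harmless because it becomes a planar radical in step 6.

Step 6
Reactants: 8 epoxy propargyl ether (epimer mixture)
Product: 9 [(2R,3S)-2-ArT-4-methylideneoxolan-3-yl]methanol (2,3-trans)
Conditions: Cp2TiCl2 (2.5 equiv), Zn dust, THF, rt; then 1 M HCl, 0 °C, brief
Reagents that add atoms: none
Why: Nugent–RajanBabu reaction: Cp2TiCl, a trivalent titanium reagent made in the flask, opens the oxirane homolytically to the secondary β-titanoxy radical, which closes 5-exo-dig onto the alkyne, and the vinyl radical takes H from THF; the new C4 centre should form trans to ring A because the transition state places the aryl group pseudo-equatorial and the CH2OTi arm away from it.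

Step 7
Reactants: 9 [(2R,3S)-2-ArT-4-methylideneoxolan-3-yl]methanol
Product: 10 tert-butyl{[(2R,3S)-2-ArT-4-methylideneoxolan-3-yl]methoxy}dimethylsilane
Conditions: TBSCl, imidazole, DMF, rt
Reagents that add atoms: tert-butylchlorodimethylsilane, CC(C)(C)[Si](C)(C)Cl
Why: Silylation of the primary alcohol differentiates this oxygen from the one introduced next and removes the acidic proton before the organolithium step.

Step 8
Reactants: 10 silyl ether of the methylidene-oxolane
Product: 11 [(3R,4S,5R)-5-ArT-4-({[tert-butyl(dimethyl)silyl]oxy}methyl)oxolan-3-yl]methanol (3,4-cis; 4,5-trans)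
Conditions: 9-BBN, THF, 0 °C → rt; then aq. NaOH, H2O2, 0 °C
Reagents that add atoms: hydrogen peroxide, OO
Why: Hydroboration–oxidation of the 1,1-disubstituted alkene is anti-Markovnikov, and the bulky borane should add to the face anti to the adjacent CH2OTBS arm, so H enters trans to that arm and the new CH2OH ends cis to it (sets C3).

Step 9
Reactants: 11 primary alcohol
Product: 12 [(3S,4S,5R)-5-ArT-4-({[tert-butyl(dimethyl)silyl]oxy}methyl)oxolan-3-yl]methyl N,N-di(propan-2-yl)carbamate (same geometry as 11; the C3 label changes by CIP priority only)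
Conditions: i-Pr2NCOCl, Et3N, CH2Cl2, reflux
Reagents that add atoms: N,N-di(propan-2-yl)carbamoyl chloride, CC(C)N(C(C)C)C(Cl)=O
Why: Carbamoylation of the primary alcohol installs the Hoppe directing and leaving group needed for the key step; no stereocentre is touched.

Step 10
Reactants: 13 2-methoxy-4-(4,4,5,5-tetramethyl-1,3,2-dioxaborolan-2-yl)phenol
Product: 14 [2-methoxy-4-(4,4,5,5-tetramethyl-1,3,2-dioxaborolan-2-yl)phenoxy]tri(propan-2-yl)silane (ArT–Bpin)
Conditions: TIPSCl, imidazole, DMF, rt
Reagents that add atoms: chlorotri(propan-2-yl)silane, CC(C)[Si](Cl)(C(C)C)C(C)C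
Why: Silyl ether formation removes the phenolic proton, which would quench the lithiated carbamate, and leaves the boronate untouched.

Step 11
Reactants: 12 carbamate; 14 ArT–Bpin
Product: 18 (S)-[(3S,4S,5R)-5-ArT-4-({[tert-butyl(dimethyl)silyl]oxy}methyl)oxolan-3-yl](ArT)methanol, via lithiated carbamate 15 (not isolated), via lithium boronate complex 16 (not isolated), via secondary pinacol boronate 17 (not isolated)
Conditions: s-BuLi, (+)-sparteine, Et2O, −78 °C; then 14, −78 °C; MgBr2·OEt2, −78 °C → reflux; then aq. NaOH, H2O2, THF, 0 °C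
Reagents that add atoms: hydrogen peroxide, OO
Why: s-BuLi/(+)-sparteine, held by the carbamate C=O, removes one diastereotopic H of the O–CH2 group to give the configurationally stable α-lithio carbamate 15, boronate 14 captures it with retention to give ate complex 16, on warming with MgBr2 ring B shifts from boron to carbon anti to the leaving carbamate (1,2-metallate rearrangement, inversion at carbon) to form the ring B–Cα bond in 17, and peroxide replaces boron by OH with retention. The closest known reaction type is the lithiation–borylation of primary alkyl carbamates with aryl pinacol boronates, which is established for secondary benzylic alcohols. No ring is closed. The new Cα stereocentre is controlled by the chiral diamine in the deprotonation, and the fixed retention–inversion–retention sequence converts the (R)-lithio centre into the (S)-carbinol. The step needs site selectivity for the carbamate CH2 over the benzylic C5–H of the 2-aryl oxolane and the positions ortho to OMe, which pre-complexation of the base to the carbamate carbonyl at −78 °C in Et2O should secure, and it needs complete migration, which MgBr2 and the electron-rich migrating aryl favour. The three ring stereocentres never sit next to a carbonyl group, so they cannot epimerise.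

Step 12
Reactants: 18 tris-silyl ether
Product: 19 4-[(S)-hydroxy[(3S,4S,5R)-5-(4-hydroxy-3-methoxyphenyl)-4-(hydroxymethyl)oxolan-3-yl]methyl]-2-methoxyphenol (target)
Conditions: TBAF, AcOH, THF, 0 °C → rt
Reagents that add atoms: none
Why: Fluoride-mediated desilylation cleaves the two aryl and one alkyl Si–O bonds under acetic acid-buffered conditions that avoid acid ionisation of the p-hydroxybenzylic alcohol and base-induced quinone methide formation, so all four stereocentres should be retained.

**Compound list**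
1 | vanillin (4-hydroxy-3-methoxybenzaldehyde) | COc1cc(C=O)ccc1O | starting material
2 | 3-methoxy-4-{[tri(propan-2-yl)silyl]oxy}benzaldehyde | COc1cc(C=O)ccc1O[Si](C(C)C)(C(C)C)C(C)C | intermediate
3 | vinylmagnesium bromide | C=C[Mg]Br | starting material
4 | rac-1-ArT-prop-2-en-1-ol | C=CC(O)c1ccc(O[Si](C(C)C)(C(C)C)C(C)C)c(OC)c1 | intermediate
5 | (1R)-1-ArT-prop-2-en-1-ol | C=C[C@@H](O)c1ccc(O[Si](C(C)C)(C(C)C)C(C)C)c(OC)c1 | intermediate
6 | 3-bromoprop-1-yne | C#CCBr | starting material
7 | (1R)-1-ArT-prop-2-en-1-yl prop-2-yn-1-yl ether | C=C[C@@H](OCC#C)c1ccc(O[Si](C(C)C)(C(C)C)C(C)C)c(OC)c1 | intermediate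
8 | (S)-ArT(oxiran-2-yl)methyl prop-2-yn-1-yl ether, both oxirane epimers | C#CCO[C@H](C1CO1)c1ccc(O[Si](C(C)C)(C(C)C)C(C)C)c(OC)c1 | intermediate
9 | [(2R,3S)-2-ArT-4-methylideneoxolan-3-yl]methanol | C=C1CO[C@@H](c2ccc(O[Si](C(C)C)(C(C)C)C(C)C)c(OC)c2)[C@@H]1CO | intermediate
10 | tert-butyl{[(2R,3S)-2-ArT-4-methylideneoxolan-3-yl]methoxy}dimethylsilane | C=C1CO[C@@H](c2ccc(O[Si](C(C)C)(C(C)C)C(C)C)c(OC)c2)[C@@H]1CO[Si](C)(C)C(C)(C)C | intermediate
11 | [(3R,4S,5R)-5-ArT-4-({[tert-butyl(dimethyl)silyl]oxy}methyl)oxolan-3-yl]methanol | OC[C@@H]1CO[C@@H](c2ccc(O[Si](C(C)C)(C(C)C)C(C)C)c(OC)c2)[C@@H]1CO[Si](C)(C)C(C)(C)C | intermediate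
12 | [(3S,4S,5R)-5-ArT-4-({[tert-butyl(dimethyl)silyl]oxy}methyl)oxolan-3-yl]methyl N,N-di(propan-2-yl)carbamate | CC(C)N(C(C)C)C(=O)OC[C@@H]1CO[C@@H](c2ccc(O[Si](C(C)C)(C(C)C)C(C)C)c(OC)c2)[C@@H]1CO[Si](C)(C)C(C)(C)C | intermediate
13 | 2-methoxy-4-(4,4,5,5-tetramethyl-1,3,2-dioxaborolan-2-yl)phenol | COc1cc(B2OC(C)(C)C(C)(C)O2)ccc1O | starting material
14 | [2-methoxy-4-(4,4,5,5-tetramethyl-1,3,2-dioxaborolan-2-yl)phenoxy]tri(propan-2-yl)silane | COc1cc(B2OC(C)(C)C(C)(C)O2)ccc1O[Si](C(C)C)(C(C)C)C(C)C | intermediate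
15 | α-lithio derivative of 12, (R) at the lithiated O–CH carbon ((+)-sparteine-bound) | CC(C)N(C(C)C)C(=O)O[C@H]([Li])[C@@H]1CO[C@@H](c2ccc(O[Si](C(C)C)(C(C)C)C(C)C)c(OC)c2)[C@@H]1CO[Si](C)(C)C(C)(C)C | intermediate
16 | lithium boronate (ate) complex of 15 with 14, boron in the place of lithium | [Li+].CC(C)N(C(C)C)C(=O)O[C@H]([B-]1(c2ccc(O[Si](C(C)C)(C(C)C)C(C)C)c(OC)c2)OC(C)(C)C(C)(C)O1)[C@@H]1CO[C@@H](c2ccc(O[Si](C(C)C)(C(C)C)C(C)C)c(OC)c2)[C@@H]1CO[Si](C)(C)C(C)(C)C | intermediate
17 | secondary benzylic pinacol boronate, (S) at the boron-bearing carbon (Bpin in the place later taken by OH in 18) | COc1cc([C@@H](B2OC(C)(C)C(C)(C)O2)[C@@H]2CO[C@@H](c3ccc(O[Si](C(C)C)(C(C)C)C(C)C)c(OC)c3)[C@@H]2CO[Si](C)(C)C(C)(C)C)ccc1O[Si](C(C)C)(C(C)C)C(C)C | intermediate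
18 | (S)-[(3S,4S,5R)-5-ArT-4-({[tert-butyl(dimethyl)silyl]oxy}methyl)oxolan-3-yl](ArT)methanol | COc1cc([C@@H](O)[C@@H]2CO[C@@H](c3ccc(O[Si](C(C)C)(C(C)C)C(C)C)c(OC)c3)[C@@H]2CO[Si](C)(C)C(C)(C)C)ccc1O[Si](C(C)C)(C(C)C)C(C)C | intermediate
19 | 4-[(S)-hydroxy[(3S,4S,5R)-5-(4-hydroxy-3-methoxyphenyl)-4-(hydroxymethyl)oxolan-3-yl]methyl]-2-methoxyphenol | COc1cc([C@@H](O)[C@@H]2CO[C@@H](c3ccc(O)c(OC)c3)[C@@H]2CO)ccc1O | target

Total step count: 12. Longest linear sequence: 11 steps (1–9, 11, 12) from vanillin.

**Steps most likely to fail**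

Step 11. Deprotonation may go astray (at the benzylic C5–H of the 2-aryl oxolane or ortho to a methoxy group), the (+)-sparteine/substrate pairing may be mismatched so that selection between the two CH2 hydrogens erodes, or the 1,2-migration may stall. The fallback makes the same bond by carbonyl addition. It sets out from 11: Dess–Martin oxidation (NaHCO3, CH2Cl2) should give (3S,4S,5R)-5-ArT-4-({[tert-butyl(dimethyl)silyl]oxy}methyl)oxolane-3-carbaldehyde F1. Commercial 4-bromo-2-methoxyphenol F2 is silylated (TIPSCl, imidazole) to (4-bromo-2-methoxyphenoxy)tri(propan-2-yl)silane F3, which with Mg in THF gives (3-methoxy-4-{[tri(propan-2-yl)silyl]oxy}phenyl)magnesium bromide F4. Addition of F4 to F1 at −78 °C should follow the Felkin–Anh model (ring carbon C4 with its CH2OTBS arm anti to the nucleophile, ring CH2 on the inside). This is the sense that leads to 18, where the route is rejoined; the cold addition limits epimerisation of the cis aldehyde.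

Step 6. The β-titanoxy radical may be reduced by a second trivalent titanium and eliminate to the deoxygenated alkene before ring closure, or the trans selection in the ring closure may be weak. The fallback closes the ring by a closed-shell organopalladium pathway that needs no epoxide. It sets out from 7: Pd(OAc)2-catalysed borylative cyclisation of the 1,6-enyne with bis(pinacolato)diboron (MeOH, toluene, 50 °C; alkyne hydropalladation, alkene insertion, C–B bond formation) should give 2-{[(2R,3R)-2-ArT-4-methylideneoxolan-3-yl]methyl}-4,4,5,5-tetramethyl-1,3,2-dioxaborolane F5, with the aryl group again pseudo-equatorial. Oxidation of the C–B bond (NaOH, H2O2) gives 9, where the route is rejoined.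

Step 8. The borane may approach the exocyclic alkene from the face syn to the silyloxymethyl arm, so that the face selection that sets C3 is poor. The fallback sets C3 in the ring closure instead. It sets out from 8: dicyclohexylborane-catalysed hydroboration of the terminal alkyne with pinacolborane should give the (E)-alkenyl boronate 2-[(E)-3-{(S)-ArT(oxiran-2-yl)methoxy}prop-1-en-1-yl]-4,4,5,5-tetramethyl-1,3,2-dioxaborolane F6. Cp2TiCl-mediated epoxide opening and 5-exo-trig closure onto the boron-bearing alkene through a Beckwith–Houk chair transition state should then give [(2R,3S,4S)-2-ArT-4-[(4,4,5,5-tetramethyl-1,3,2-dioxaborolan-2-yl)methyl]oxolan-3-yl]methanol F7 (3,4-cis, 2,3-trans). Silylation (TBSCl, imidazole) gives tert-butyl{[(2R,3S,4S)-2-ArT-4-[(4,4,5,5-tetramethyl-1,3,2-dioxaborolan-2-yl)methyl]oxolan-3-yl]methoxy}dimethylsilane F8, and oxidation of the C–B bond (NaOH, H2O2) gives 11, where the route is rejoined.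

**Further compounds**
F1 | step 11 | (3S,4S,5R)-5-ArT-4-({[tert-butyl(dimethyl)silyl]oxy}methyl)oxolane-3-carbaldehyde | O=C[C@@H]1CO[C@@H](c2ccc(O[Si](C(C)C)(C(C)C)C(C)C)c(OC)c2)[C@@H]1CO[Si](C)(C)C(C)(C)C
F2 | step 11 | 4-bromo-2-methoxyphenol | COc1cc(Br)ccc1O
F3 | step 11 | (4-bromo-2-methoxyphenoxy)tri(propan-2-yl)silane | COc1cc(Br)ccc1O[Si](C(C)C)(C(C)C)C(C)C
F4 | step 11 | (3-methoxy-4-{[tri(propan-2-yl)silyl]oxy}phenyl)magnesium bromide | COc1cc([Mg]Br)ccc1O[Si](C(C)C)(C(C)C)C(C)C
F5 | step 6 | 2-{[(2R,3R)-2-ArT-4-methylideneoxolan-3-yl]methyl}-4,4,5,5-tetramethyl-1,3,2-dioxaborolane | C=C1CO[C@@H](c2ccc(O[Si](C(C)C)(C(C)C)C(C)C)c(OC)c2)[C@@H]1CB3OC(C)(C)C(C)(C)O3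
F6 | step 8 | 2-[(E)-3-{(S)-ArT(oxiran-2-yl)methoxy}prop-1-en-1-yl]-4,4,5,5-tetramethyl-1,3,2-dioxaborolane, both oxirane epimers | CC1(C)OB(OC1(C)C)/C=C/CO[C@H](C2CO2)c3ccc(O[Si](C(C)C)(C(C)C)C(C)C)c(OC)c3
F7 | step 8 | [(2R,3S,4S)-2-ArT-4-[(4,4,5,5-tetramethyl-1,3,2-dioxaborolan-2-yl)methyl]oxolan-3-yl]methanol | CC1(C)OB(C[C@@H]2CO[C@@H](c3ccc(O[Si](C(C)C)(C(C)C)C(C)C)c(OC)c3)[C@@H]2CO)OC1(C)C
F8 | step 8 | tert-butyl{[(2R,3S,4S)-2-ArT-4-[(4,4,5,5-tetramethyl-1,3,2-dioxaborolan-2-yl)methyl]oxolan-3-yl]methoxy}dimethylsilane | CC1(C)OB(C[C@@H]2CO[C@@H](c3ccc(O[Si](C(C)C)(C(C)C)C(C)C)c(OC)c3)[C@@H]2CO[Si](C)(C)C(C)(C)C)OC1(C)C
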